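**Retrosynthetic overview**

- The C7–CH2–pyranone bond is cut last: the C7 hydroxymethyl group ionises to a quinone-methide-like cation that benzylates C3 of 6-ethyl-4-hydroxy-5-methylpyran-2-one, and MOM removal follows. The C5 acetyl group comes from lithiation between the two MOM ethers.
- The exocyclic methylene on the C2 side chain comes from a C1′ carbinol (oxidation, then titanium methylenation); C1′ is the side-chain carbon on C2.
- The strategy rests on the dihydrofuran ring. O1 (on C7a) and C3 (on C3a) sit on adjacent benzene carbons, and O1–C2–C3 is the O–CH–CH2 unit of a terminal epoxide whose CH is the C2 stereocentre. One palladium/norbornene annulation of an aryl iodide (iodine at C7a, free C–H at C3a, CH2OTBS at C7) with the (R)-epoxide therefore makes C3a–C3 and O1–C7a.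
- The aryl iodide comes from 1-iodo-3,5-dimethoxybenzene, the epoxide from acrolein and homoprenyl bromide through a Sharpless kinetic resolution, and the pyranone from pentan-3-one and malonyl dichloride.
- Ring order: the benzene ring is bought, the pyranone ring is built separately (step 16), and the dihydrofuran ring is closed in the key step.

Key step: step 9

Assumption: benzofuran numbering is used for the core. The single stereocentre of the target, C2, is (R). The C1′ configuration of the intermediates is irrelevant because C1′ is oxidised in step 11, and the kinetic resolution is stopped below half conversion so that the epoxy alcohol can be taken as one enantiomer.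

**Route**

Step 1
Reactants: 1 1-iodo-3,5-dimethoxybenzene
Product: 3 2-iodo-4,6-dimethoxybenzaldehyde, via aryl iminium salt 2 (not isolated)
Conditions: POCl3, DMF, 0 °C → 80 °C; then ice-water
Reagents that add atoms: N,N-dimethylformamide, CN(C)C=O (formyl carbon); water, O (aldehyde oxygen)
Why: Vilsmeier–Haack formylation should occur mainly next to iodine, para to one methoxy group and ortho to the other (two equivalent sites, less crowded than the position between the methoxy groups), and the iminium salt is hydrolysed on work-up.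

Step 2
Reactants: 3 2-iodo-4,6-dimethoxybenzaldehyde
Product: 4 2,4-dihydroxy-6-iodobenzaldehyde
Conditions: BBr3 (excess), CH2Cl2, −78 °C → rt; then H2O
Reagents that add atoms: none
Why: Lewis-acid cleavage of both aryl methyl ethers (the ortho one assisted by chelation to the aldehyde) should leave the aryl iodide and the aldehyde intact.

Step 3
Reactants: 4 2,4-dihydroxy-6-iodobenzaldehyde
Product: 5 2-iodo-4,6-bis(methoxymethoxy)benzaldehyde
Conditions: MOMCl, iPr2NEt, CH2Cl2, 0 °C → rt
Reagents that add atoms: chloromethyl methyl ether, COCCl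
Why: O-alkylation of both phenols gives MOM ethers, which tolerate carbonate base at 90 °C and later direct lithiation to C5.

Step 4
Reactants: 5 2-iodo-4,6-bis(methoxymethoxy)benzaldehyde
Product: 6 [2-iodo-4,6-bis(methoxymethoxy)phenyl]methanol
Conditions: NaBH4, MeOH/THF, 0 °C
Reagents that add atoms: none
Why: Hydride reduction of the aldehyde, to which the aryl iodide and the acetals are inert.

Step 5
Reactants: 6 [2-iodo-4,6-bis(methoxymethoxy)phenyl]methanol
Product: 7 tert-butyl{[2-iodo-4,6-bis(methoxymethoxy)phenyl]methoxy}dimethylsilane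
Conditions: TBSCl, imidazole, DMF, rt
Reagents that add atoms: tert-butyldimethylsilyl chloride, CC(C)(C)[Si](C)(C)Cl
Why: Silylation of the primary alcohol supplies the ortho substituent that the norbornene relay needs and keeps the C7 benzylic oxygen for the end game.

Step 6
Reactants: 8 5-bromo-2-methylpent-2-ene; 9 acrolein
Product: 11 (±)-7-methylocta-1,6-dien-3-ol, via homoprenylmagnesium bromide 10 (not isolated)
Conditions: Mg, THF, 35 °C; then acrolein, −78 °C; sat. aq NH4Cl
Reagents that add atoms: none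
Why: Grignard formation and 1,2-addition to the enal at low temperature should give the racemic secondary allylic alcohol.

Step 7
Reactants: 11 (±)-7-methylocta-1,6-dien-3-ol
Product: 12 (1S)-5-methyl-1-[(2R)-oxiran-2-yl]hex-4-en-1-ol
Conditions: Ti(OiPr)4 (0.15 equiv), L-(+)-diisopropyl tartrate (0.2 equiv), t-BuOOH (0.45 equiv), 4 Å MS, CH2Cl2, −20 °C
Reagents that add atoms: tert-butyl hydroperoxide, CC(C)(C)OO
Why: In this Sharpless kinetic resolution the L-(+)-tartrate catalyst epoxidises the matched (S)-alcohol on the face that gives the erythro epoxy alcohol with an (R) oxirane carbon, while the (R)-alcohol is left behind and the remote trisubstituted alkene, having no allylic hydroxyl, is not attacked.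

Step 8
Reactants: 12 (1S)-5-methyl-1-[(2R)-oxiran-2-yl]hex-4-en-1-ol
Product: 13 (2R)-2-{(1S)-1-[(2-methoxypropan-2-yl)oxy]-5-methylhex-4-en-1-yl}oxirane
Conditions: 2-methoxypropene, PPTS (cat.), CH2Cl2, 0 °C
Reagents that add atoms: 2-methoxypropene, C=C(C)OC
Why: Acid-catalysed addition of the alcohol to the enol ether gives a mixed acetone ketal (MOP) that is base-stable, adds no stereocentre and forms under conditions too mild to open the epoxide.

Step 9
Reactants: 7 tert-butyl{[2-iodo-4,6-bis(methoxymethoxy)phenyl]methoxy}dimethylsilane; 13 (2R)-2-{(1S)-1-[(2-methoxypropan-2-yl)oxy]-5-methylhex-4-en-1-yl}oxirane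
Product: 14 tert-butyl({(2R)-2-{(1S)-1-[(2-methoxypropan-2-yl)oxy]-5-methylhex-4-en-1-yl}-4,6-bis(methoxymethoxy)-2,3-dihydro-1-benzofuran-7-yl}methoxy)dimethylsilane
Conditions: Pd(OAc)2 (10 mol%), XPhos (20 mol%), isopropyl bicyclo[2.2.1]hept-5-ene-2-carboxylate (50 mol%), Cs2CO3, NMP, 90 °C
Reagents that add atoms: none
Why: This is a Catellani-type palladium/norbornene annulation of an aryl iodide with a terminal epoxide, a known route to 2,3-dihydrobenzofurans: zerovalent palladium inserts into the C–I bond of 7, norbornene insertion and palladation of the only free ortho C–H (the future C3a) give an aryl–norbornyl palladacycle, and this opens epoxide 13 by SN2-like oxidative addition at its unsubstituted CH2 and reductively eliminates to form C3a–C3. Both ortho positions are then occupied (the CH2OTBS group at C7 is the required ortho substituent), so norbornene is expelled by β-carbon elimination and the freed C2 alkoxide binds divalent palladium at C7a. The dihydrofuran ring is closed by C(aryl)–O reductive elimination from this six-membered oxapalladacycle, forming O1–C7a and returning zerovalent palladium. No stereocentre is created: C2 is the epoxide CH, which is never a reacting centre, so the (R) configuration of 13 is carried over unchanged, as is C1′. The step needs opening at CH2 only (secured by the steric bias of a monosubstituted oxirane), a single ortho functionalisation (only one ortho C–H exists) and indifference to the trisubstituted alkene (norbornene inserts far faster); the C1′ oxygen is kept as the MOP ether because a vinyl epoxide would ionise on zerovalent palladium and a free hydroxyl could compete in C–O bond formation. The weak point is palladation of the C–H that lies next to the C4 MOM ether.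

Step 10
Reactants: 14 tert-butyl({(2R)-2-{(1S)-1-[(2-methoxypropan-2-yl)oxy]-5-methylhex-4-en-1-yl}-4,6-bis(methoxymethoxy)-2,3-dihydro-1-benzofuran-7-yl}methoxy)dimethylsilane
Product: 15 (1S)-1-[(2R)-7-({[tert-butyl(dimethyl)silyl]oxy}methyl)-4,6-bis(methoxymethoxy)-2,3-dihydro-1-benzofuran-2-yl]-5-methylhex-4-en-1-ol
Conditions: PPTS (cat.), MeOH, 0 °C
Reagents that add atoms: none
Why: Transketalisation removes the mixed acetone ketal with a trace of weak acid far faster than aryl MOM ethers or the silyl ether are affected.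

Step 11
Reactants: 15 (1S)-1-[(2R)-7-({[tert-butyl(dimethyl)silyl]oxy}methyl)-4,6-bis(methoxymethoxy)-2,3-dihydro-1-benzofuran-2-yl]-5-methylhex-4-en-1-ol
Product: 16 1-[(2R)-7-({[tert-butyl(dimethyl)silyl]oxy}methyl)-4,6-bis(methoxymethoxy)-2,3-dihydro-1-benzofuran-2-yl]-5-methylhex-4-en-1-one
Conditions: Dess–Martin periodinane, pyridine, CH2Cl2, 0 °C
Reagents that add atoms: none
Why: Dess–Martin oxidation under buffered conditions converts the C1′ carbinol into the ketone without touching the alkene or the electron-rich arene and without enolising toward C2.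

Step 12
Reactants: 16 1-[(2R)-7-({[tert-butyl(dimethyl)silyl]oxy}methyl)-4,6-bis(methoxymethoxy)-2,3-dihydro-1-benzofuran-2-yl]-5-methylhex-4-en-1-one
Product: 17 tert-butyl{[(2R)-2-(6-methylhepta-1,5-dien-2-yl)-4,6-bis(methoxymethoxy)-2,3-dihydro-1-benzofuran-7-yl]methoxy}dimethylsilane
Conditions: Cp2TiMe2, toluene, 65 °C, dark
Reagents that add atoms: dimethyltitanocene Cp2TiMe2, C[Ti](C)(C1C=CC=C1)C1C=CC=C1 (the CH2 carbon)
Why: In this Petasis methylenation, thermally formed Cp2Ti=CH2 converts the ketone to the 1,1-disubstituted alkene by cycloaddition and cycloreversion under non-basic conditions, which is why it is preferred to a phosphorus ylide for an α-aryloxy ketone with an enolisable C2–H.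

Step 13
Reactants: 17 tert-butyl{[(2R)-2-(6-methylhepta-1,5-dien-2-yl)-4,6-bis(methoxymethoxy)-2,3-dihydro-1-benzofuran-7-yl]methoxy}dimethylsilane
Product: 19 1-[(2R)-7-({[tert-butyl(dimethyl)silyl]oxy}methyl)-4,6-bis(methoxymethoxy)-2-(6-methylhepta-1,5-dien-2-yl)-2,3-dihydro-1-benzofuran-5-yl]ethan-1-one, via C5 aryllithium 18 (not isolated)
Conditions: n-BuLi (1.2 equiv), THF, −20 → 0 °C; then N-methoxy-N-methylacetamide, −78 → 0 °C; sat. aq NH4Cl
Reagents that add atoms: N-methoxy-N-methylacetamide, CON(C)C(C)=O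
Why: Directed ortho-metalation removes C5–H, the only aromatic hydrogen and one flanked by two MOM ethers, and the aryllithium is acylated once through the stable chelated tetrahedral adduct of the N-methoxy-N-methyl amide.

Step 14
Reactants: 19 1-[(2R)-7-({[tert-butyl(dimethyl)silyl]oxy}methyl)-4,6-bis(methoxymethoxy)-2-(6-methylhepta-1,5-dien-2-yl)-2,3-dihydro-1-benzofuran-5-yl]ethan-1-one
Product: 20 1-[(2R)-7-(hydroxymethyl)-4,6-bis(methoxymethoxy)-2-(6-methylhepta-1,5-dien-2-yl)-2,3-dihydro-1-benzofuran-5-yl]ethan-1-one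
Conditions: TBAF, THF, 0 °C
Reagents that add atoms: none
Why: Fluoride-mediated desilylation frees the C7 benzylic alcohol while MOM ethers, ketone and alkenes are inert.

Step 15
Reactants: 21 pentan-3-one
Product: 22 trimethyl(pent-2-en-3-yloxy)silane
Conditions: TMSOTf, Et3N, CH2Cl2, 0 °C
Reagents that add atoms: trimethylsilyl trifluoromethanesulfonate, C[Si](C)(C)OS(=O)(=O)C(F)(F)F
Why: Soft enolisation and O-silylation of the symmetrical ketone gives the silyl enol ether with no regiochemical question (the alkene geometry is irrelevant).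

Step 16
Reactants: 22 trimethyl(pent-2-en-3-yloxy)silane
Product: 24 6-ethyl-4-hydroxy-5-methyl-2H-pyran-2-one, via 4-methyl-3,5-dioxoheptanoyl chloride 23 (not isolated)
Conditions: malonyl dichloride, Et2O, −78 °C → rt
Reagents that add atoms: malonyl dichloride, O=C(Cl)CC(Cl)=O
Why: Malonyl dichloride C-acylates the silyl enol ether and the resulting diketo acid chloride lactonises through its enol oxygen, the established pyranone synthesis from enol ethers and malonyl dichloride.

Step 17
Reactants: 20 1-[(2R)-7-(hydroxymethyl)-4,6-bis(methoxymethoxy)-2-(6-methylhepta-1,5-dien-2-yl)-2,3-dihydro-1-benzofuran-5-yl]ethan-1-one; 24 6-ethyl-4-hydroxy-5-methyl-2H-pyran-2-one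
Product: 25 3-{[(2R)-5-acetyl-4,6-bis(methoxymethoxy)-2-(6-methylhepta-1,5-dien-2-yl)-2,3-dihydro-1-benzofuran-7-yl]methyl}-6-ethyl-4-hydroxy-5-methyl-2H-pyran-2-one
Conditions: camphorsulfonic acid (10 mol%), 4 Å MS, MeCN, rt → 40 °C
Reagents that add atoms: none
Why: In this Friedel–Crafts-type benzylation the benzylic alcohol, ortho to O1 and to the C6 MOM ether and para to the C4 MOM ether, ionises under mild acid to a quinone-methide-like oxocarbenium ion that is captured at the nucleophilic C3 of the 4-hydroxypyranone, C-alkylation being the thermodynamic outcome because O-alkylation is reversible.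

Step 18
Reactants: 25 3-{[(2R)-5-acetyl-4,6-bis(methoxymethoxy)-2-(6-methylhepta-1,5-dien-2-yl)-2,3-dihydro-1-benzofuran-7-yl]methyl}-6-ethyl-4-hydroxy-5-methyl-2H-pyran-2-one
Product: 26 3-{[(2R)-5-acetyl-4,6-dihydroxy-2-(6-methylhepta-1,5-dien-2-yl)-2,3-dihydro-1-benzofuran-7-yl]methyl}-6-ethyl-4-hydroxy-5-methyl-2H-pyran-2-one (CNP0294086.1)
Conditions: HCl (ca. 1 M in MeOH), MeOH/THF, 0 °C → rt
Reagents that add atoms: none
Why: Acid-catalysed acetal methanolysis should cleave the two MOM ethers, both ortho to the acetyl group and therefore labile, under conditions mild enough to spare the two alkenes and the allylic C2–O1 bond.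

**Compound list**

1 | 1-iodo-3,5-dimethoxybenzene | COc1cc(I)cc(OC)c1 | starting material
2 | N-[(2-iodo-4,6-dimethoxyphenyl)methylidene]-N-methylmethanaminium dichlorophosphate | C[N+](C)=Cc1c(I)cc(OC)cc1OC.[O-]P(Cl)(Cl)=O | intermediate (not isolated)
3 | 2-iodo-4,6-dimethoxybenzaldehyde | O=Cc1c(I)cc(OC)cc1OC | intermediate
4 | 2,4-dihydroxy-6-iodobenzaldehyde | O=Cc1c(I)cc(O)cc1O | intermediate
5 | 2-iodo-4,6-bis(methoxymethoxy)benzaldehyde | O=Cc1c(I)cc(OCOC)cc1OCOC | intermediate
6 | [2-iodo-4,6-bis(methoxymethoxy)phenyl]methanol | OCc1c(I)cc(OCOC)cc1OCOC | intermediate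
7 | tert-butyl{[2-iodo-4,6-bis(methoxymethoxy)phenyl]methoxy}dimethylsilane | CC(C)(C)[Si](C)(C)OCc1c(I)cc(OCOC)cc1OCOC | intermediate
8 | 5-bromo-2-methylpent-2-ene | CC(C)=CCCBr | starting material
9 | acrolein (prop-2-enal) | C=CC=O | starting material
10 | (4-methylpent-3-en-1-yl)magnesium bromide | CC(C)=CCC[Mg]Br | intermediate (not isolated)
11 | (±)-7-methylocta-1,6-dien-3-ol | C=CC(O)CCC=C(C)C | intermediate
12 | (1S)-5-methyl-1-[(2R)-oxiran-2-yl]hex-4-en-1-ol | CC(C)=CCC[C@H](O)[C@H]1CO1 | intermediate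
13 | (2R)-2-{(1S)-1-[(2-methoxypropan-2-yl)oxy]-5-methylhex-4-en-1-yl}oxirane | CC(C)=CCC[C@H](OC(C)(C)OC)[C@H]1CO1 | intermediate
14 | tert-butyl({(2R)-2-{(1S)-1-[(2-methoxypropan-2-yl)oxy]-5-methylhex-4-en-1-yl}-4,6-bis(methoxymethoxy)-2,3-dihydro-1-benzofuran-7-yl}methoxy)dimethylsilane | CC(C)=CCC[C@H](OC(C)(C)OC)[C@H]1Cc2c(OCOC)cc(OCOC)c(CO[Si](C)(C)C(C)(C)C)c2O1 | intermediate
15 | (1S)-1-[(2R)-7-({[tert-butyl(dimethyl)silyl]oxy}methyl)-4,6-bis(methoxymethoxy)-2,3-dihydro-1-benzofuran-2-yl]-5-methylhex-4-en-1-ol | CC(C)=CCC[C@H](O)[C@H]1Cc2c(OCOC)cc(OCOC)c(CO[Si](C)(C)C(C)(C)C)c2O1 | intermediate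
16 | 1-[(2R)-7-({[tert-butyl(dimethyl)silyl]oxy}methyl)-4,6-bis(methoxymethoxy)-2,3-dihydro-1-benzofuran-2-yl]-5-methylhex-4-en-1-one | CC(C)=CCCC(=O)[C@H]1Cc2c(OCOC)cc(OCOC)c(CO[Si](C)(C)C(C)(C)C)c2O1 | intermediate
17 | tert-butyl{[(2R)-2-(6-methylhepta-1,5-dien-2-yl)-4,6-bis(methoxymethoxy)-2,3-dihydro-1-benzofuran-7-yl]methoxy}dimethylsilane | C=C(CCC=C(C)C)[C@H]1Cc2c(OCOC)cc(OCOC)c(CO[Si](C)(C)C(C)(C)C)c2O1 | intermediate
18 | {(2R)-7-({[tert-butyl(dimethyl)silyl]oxy}methyl)-4,6-bis(methoxymethoxy)-2-(6-methylhepta-1,5-dien-2-yl)-2,3-dihydro-1-benzofuran-5-yl}lithium | C=C(CCC=C(C)C)[C@H]1Cc2c(OCOC)c([Li])c(OCOC)c(CO[Si](C)(C)C(C)(C)C)c2O1 | intermediate (not isolated)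
19 | 1-[(2R)-7-({[tert-butyl(dimethyl)silyl]oxy}methyl)-4,6-bis(methoxymethoxy)-2-(6-methylhepta-1,5-dien-2-yl)-2,3-dihydro-1-benzofuran-5-yl]ethan-1-one | C=C(CCC=C(C)C)[C@H]1Cc2c(OCOC)c(C(C)=O)c(OCOC)c(CO[Si](C)(C)C(C)(C)C)c2O1 | intermediate
20 | 1-[(2R)-7-(hydroxymethyl)-4,6-bis(methoxymethoxy)-2-(6-methylhepta-1,5-dien-2-yl)-2,3-dihydro-1-benzofuran-5-yl]ethan-1-one | C=C(CCC=C(C)C)[C@H]1Cc2c(OCOC)c(C(C)=O)c(OCOC)c(CO)c2O1 | intermediate
21 | pentan-3-one | CCC(=O)CC | starting material
22 | trimethyl(pent-2-en-3-yloxy)silane | CC=C(CC)O[Si](C)(C)C | intermediate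
23 | 4-methyl-3,5-dioxoheptanoyl chloride | CCC(=O)C(C)C(=O)CC(Cl)=O | intermediate (not isolated)
24 | 6-ethyl-4-hydroxy-5-methyl-2H-pyran-2-one | CCc1oc(=O)cc(O)c1C | intermediate
25 | 3-{[(2R)-5-acetyl-4,6-bis(methoxymethoxy)-2-(6-methylhepta-1,5-dien-2-yl)-2,3-dihydro-1-benzofuran-7-yl]methyl}-6-ethyl-4-hydroxy-5-methyl-2H-pyran-2-one | C=C(CCC=C(C)C)[C@H]1Cc2c(OCOC)c(C(C)=O)c(OCOC)c(Cc3c(O)c(C)c(CC)oc3=O)c2O1 | intermediate
26 | 3-{[(2R)-5-acetyl-4,6-dihydroxy-2-(6-methylhepta-1,5-dien-2-yl)-2,3-dihydro-1-benzofuran-7-yl]methyl}-6-ethyl-4-hydroxy-5-methyl-2H-pyran-2-one | C=C(CCC=C(C)C)[C@H]1Cc2c(O)c(C(C)=O)c(O)c(Cc3c(O)c(C)c(CC)oc3=O)c2O1 | target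

**Step count**

Total: 18 steps. Longest linear sequence: 13 steps (steps 1–5, 9–14, 17 and 18).

**Steps most likely to fail**

1. Step 9. Palladation of the C–H wedged between the iodine-bearing carbon and the C4 MOM ether may be too slow, so that protodeiodination, norbornene-retaining adducts or direct ipso coupling take over; opening of the epoxide by the crowded palladacycle may also stall. A bridgehead-substituted norbornene would be tried first. The fallback abandons the epoxide relay, sets out from 7 and returns at 17.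
   - Miyaura borylation of 7 (Pd(dppf)Cl2, bis(pinacolato)diboron, KOAc, dioxane, 80 °C) would give 2-[2-({[tert-butyl(dimethyl)silyl]oxy}methyl)-3,5-bis(methoxymethoxy)phenyl]-4,4,5,5-tetramethyl-1,3,2-dioxaborolane F1.
   - Oxidation (H2O2, NaOH, THF, 0 °C) would give 2-({[tert-butyl(dimethyl)silyl]oxy}methyl)-3,5-bis(methoxymethoxy)phenol F2, which already carries O1.
   - Amine-mediated ortho bromination (NBS, cat. iPr2NH, CH2Cl2, −78 → 0 °C) should place bromine on the future C3a in preference to the more crowded position between the MOM ethers, giving 2-bromo-6-({[tert-butyl(dimethyl)silyl]oxy}methyl)-3,5-bis(methoxymethoxy)phenol F3.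
   - An enantioselective palladium-catalysed Heck/Tsuji–Trost heteroannulation of F3 with myrcene (7-methyl-3-methylideneocta-1,6-diene, C=CC(=C)CCC=C(C)C; Pd2(dba)3, chiral sulfinamide-phosphine ligand, K2CO3, 80 °C) would form C3a–C3 by arylpalladation of the vinyl terminus and O1–C2 by phenoxide attack on the π-allyl. This gives 17 directly, with C2 set by the ligand, and makes steps 10–12 unnecessary.

2. Step 17. Ionisation of the benzylic alcohol may be outpaced by loss of MOM groups, or the cation may be diverted to O-alkylation of the pyranone or to solvent capture. The fallback sets out from 20 and returns at 25.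
   - Oxidation of 20 (MnO2, CH2Cl2, rt) would give (2R)-5-acetyl-4,6-bis(methoxymethoxy)-2-(6-methylhepta-1,5-dien-2-yl)-2,3-dihydro-1-benzofuran-7-carbaldehyde F4.
   - Organocatalytic three-component reductive alkylation of 24 with F4 and Hantzsch ester (diethyl 2,6-dimethyl-1,4-dihydropyridine-3,5-dicarboxylate; L-proline cat., CH2Cl2, rt) would pass through the Knoevenagel adduct 3-{[(2R)-5-acetyl-4,6-bis(methoxymethoxy)-2-(6-methylhepta-1,5-dien-2-yl)-2,3-dihydro-1-benzofuran-7-yl]methylidene}-6-ethyl-5-methyl-2H-pyran-2,4(3H)-dione F5, which is reduced in the same flask by hydride transfer to 25.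

3. Step 12. Enolisation of the α-aryloxy ketone toward C2 during the heated methylenation would erode the only stereocentre, and the hindered ketone may react sluggishly with the titanium methylidene. The fallback is a two-stage Peterson olefination, sets out from 16 and returns at 17.
   - Addition of Me3SiCH2Li premixed with anhydrous CeCl3 (THF, −78 °C), a nucleophilic but weakly basic reagent, would give 2-[(2R)-7-({[tert-butyl(dimethyl)silyl]oxy}methyl)-4,6-bis(methoxymethoxy)-2,3-dihydro-1-benzofuran-2-yl]-6-methyl-1-(trimethylsilyl)hept-5-en-2-ol F6 as a mixture of carbinol epimers.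
   - Base-induced syn elimination (KH, THF, 0 °C), with no carbonyl left to enolise, would give 17.

**Further compounds**

F1 | step 9 | 2-[2-({[tert-butyl(dimethyl)silyl]oxy}methyl)-3,5-bis(methoxymethoxy)phenyl]-4,4,5,5-tetramethyl-1,3,2-dioxaborolane | CC(C)(C)[Si](C)(C)OCc1c(B2OC(C)(C)C(C)(C)O2)cc(OCOC)cc1OCOC
F2 | step 9 | 2-({[tert-butyl(dimethyl)silyl]oxy}methyl)-3,5-bis(methoxymethoxy)phenol | CC(C)(C)[Si](C)(C)OCc1c(O)cc(OCOC)cc1OCOC
F3 | step 9 | 2-bromo-6-({[tert-butyl(dimethyl)silyl]oxy}methyl)-3,5-bis(methoxymethoxy)phenol | CC(C)(C)[Si](C)(C)OCc1c(O)c(Br)c(OCOC)cc1OCOC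
F4 | step 17 | (2R)-5-acetyl-4,6-bis(methoxymethoxy)-2-(6-methylhepta-1,5-dien-2-yl)-2,3-dihydro-1-benzofuran-7-carbaldehyde | C=C(CCC=C(C)C)[C@H]1Cc2c(OCOC)c(C(C)=O)c(OCOC)c(C=O)c2O1
F5 | step 17 | 3-{[(2R)-5-acetyl-4,6-bis(methoxymethoxy)-2-(6-methylhepta-1,5-dien-2-yl)-2,3-dihydro-1-benzofuran-7-yl]methylidene}-6-ethyl-5-methyl-2H-pyran-2,4(3H)-dione | C=C(CCC=C(C)C)[C@H]1Cc2c(OCOC)c(C(C)=O)c(OCOC)c(C=C3C(=O)OC(CC)=C(C)C3=O)c2O1
F6 | step 12 | 2-[(2R)-7-({[tert-butyl(dimethyl)silyl]oxy}methyl)-4,6-bis(methoxymethoxy)-2,3-dihydro-1-benzofuran-2-yl]-6-methyl-1-(trimethylsilyl)hept-5-en-2-ol | CC(C)=CCCC(O)(C[Si](C)(C)C)[C@H]1Cc2c(OCOC)cc(OCOC)c(CO[Si](C)(C)C(C)(C)C)c2O1
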